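## Structural features

The target is a cyclohexane, the quinic acid ring, numbered from the carbinol carbon C1 that carries CO2H and a tertiary OH. C2 and C6 are methylenes, and C3, C4 and C5 each carry an O-galloyl (3,4,5-trihydroxybenzoyl) ester. The three acylated carbinol carbons are contiguous, and the quaternary centre C1 is separated from them by the two CH2 groups. O1, O3 and O4 lie on one face, O5 and the carboxyl carbon on the other, so O3/O4 are cis, O4/O5 are trans and the carboxyl is cis to O5. The fragile elements are the nine free phenols (pyrogallol units, easily oxidised and intolerant of base), the three aryl esters on neighbouring secondary carbons (hydrolysis, acyl migration) and the α-hydroxy acid, so the last operation has to be neutral and reductive. The aromatic parts are trivial; the real difficulties are the quaternary C1 in its correct relationship to the C3–C5 triad and the crowded triple acylation. C3 and C5 are both R and flank C4, so the chain C2–C3–C4–C5–C6 with O3, O4 and O5 is a 1,5-dideoxy-D-arabinitol whose two CH2 ends must be bonded to one and the same carbon. If that carbon (C1) enters with two identical carboxyl arms it is not a stereocentre, the ring closure needs no stereocontrol, and C1 becomes stereogenic only when O5 later selects the one arm on its own face.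

## Logic of the disconnections

21 to 20. The ten benzylic C–O bonds (nine aryl ethers and the ester at C1) are cut last in the forward sense. The free pyrogallols and the triester of 21 tolerate neither base nor oxidants, so they are unveiled by neutral hydrogenolysis. The gain is that every earlier intermediate is lipophilic and not oxidisable. The demand is that ten benzyl groups fall in one operation without touching the three aryl esters.

20 to 18 and 19. The three ester C(=O)–O bonds at O3, O4 and O5 are cut, which releases three molecules of 19 for each molecule of 18. The aryl rings carry no stereochemistry and are available with the correct oxygen pattern as 19. The problem shrinks to the carbocycle 18. The forward step must acylate three contiguous secondary hydroxyls, leave the tertiary O1 free, and acylate O5 faster than O5 attacks the benzyl ester.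

18 to 17 to 15. The acetonide C–O bonds are restored and the benzyl ester at C1 is exchanged for the lactone bond between O5 and the carboxyl carbon. This leads to the rigid bicycle 15, in which the configuration of C1 is locked to that of C5. The forward opening must be irreversible. It is therefore done by saponification to the salt 16 and O-alkylation, never passing through the free hydroxy acid, which would relactonise.

15 to 12. The C1–O bond is cut and replaced by C1–CO2H. C1 then carries two carboxyl-level carbons that differ only in that one is lactonised, which is the signature of a malonate. The single quaternary stereocentre is thereby traced to a prochiral carbon. The forward step is a decarboxylative oxygenation at a bridgehead (through 13 and 14). Retention is enforced because a bridgehead radical can be trapped only from outside the cage.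

12 to 11 to 9 (through 10). The lactone bond O5–C(=O) is cut, giving back two identical benzyl esters on C1 and a silyl ether on O5. In 9 C1 is not stereogenic. In the forward sense O5, once freed, can reach only the ester on its own face. The demand is that O5 is the only hydroxyl liberated (the acetonide holds O3/O4) and that no free malonic acid is formed. Fluoride-triggered translactonisation on the diester meets both points and saves a step.

9 to 6 and 7 (key step). The ring bonds C1–C2 and C1–C6 are cut. This opens the ring at the only carbon that need not be stereogenic and turns C2–C6 into a pentitol chain. Traced atom by atom, sugar C1/C5 become ring C6/C2, sugar C2 (silyl ether) becomes C5, sugar C3 becomes C4 and sugar C4 becomes C3. The erythro pair O3/O4 of the pentitol closes to the cis pair, the threo pair O2/O3 to the trans pair, and the D series gives 3R,5R, so 6 and 9 carry exactly the configuration that 21 requires. The forward step needs a double SN2 at β-oxygenated primary carbons that beats elimination and oligomerisation, with no free hydroxyl in 6.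

6 to 5 to 4 to 3. The two C–I bonds are traced to C–O bonds. The question is how O2 is told apart from O1 and O5. In 3 the secondary O2 is 1,2 to C1 and 1,4 to C5 across a cis-dioxolane, so a leaving group at either end next to a free O2 invites oxirane or 2,5-anhydro ring formation. All three hydroxyls are therefore silylated first (4), the two primary silyl ethers are removed selectively (5), and the diol is iodinated (6). The demand is the standard preference for cleavage of primary over secondary silyl ethers.

3 to 2 to 1. The acetonide is traced to the pyranose form of 1, which offers exactly one cis-vicinal diol (O3/O4), and the primary alcohol at sugar C1 to the aldehyde. This reaches a commercial pentose that supplies all three carbinol centres. The forward steps are a kinetic acetonation on the pyranose and a borohydride reduction.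

## Other disconnections considered

Alternative 1: The cut is made inside each galloyl ring, at C1'–C6' and C2'–C3', six C–C bonds in all. Every arene is traced to a propioloyl ester and the furan A2 (3,4-bis(benzyloxy)furan).
- Forward step: The tri-propiolate A1 (three propioloyl groups on O3, O4 and O5 of 18) would undergo three Diels–Alder additions with A2. Acid would then open each oxa-bridged cycloadduct, with a 1,2-hydride shift, to the phenol, giving A3. Hydrogenolysis would finish as in the chosen plan.
- In its favour: The propioloyl group is sterically slim, so the triple esterification of the crowded triol should be easier than with 19; on this point the alternative is the better plan. The final deprotection is the same single hydrogenolysis, so the two plans are equal there.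
- Against it: It leaves the real problem untouched, because the cyclohexane with its four stereocentres would still have to come from steps 1–11 below. The arenes it builds can be bought with the correct oxygen pattern. Three cycloadditions and three bridge openings must all go the same way on one molecule, and each opening can place the phenol at C5' or at C2', so regiochemical errors multiply. A2 is electron-rich and sensitive to acid and air, the propiolates are Michael acceptors toward the free O1 hydroxyl, and the acid needed for aromatisation invites acyl migration.
- Comparison: Structurally the chosen plan spends its key step on the stereochemically demanding carbocycle, this one on achiral rings. Mechanistically a reagent-free cycloaddition is attractive but is followed by a cationic rearrangement with a regiochemical choice. In step count it replaces one acylation by at least two operations plus the preparation of A2.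

Alternative 2: The cut is the ring bond C1–C2, paired with the C4–O bond of the δ-lactone A4 (3-benzyloxy, 5-silyloxy and 6-vinyl, the last two trans).
- Forward step: Enolisation and O-silylation of A4 would give the ketene acetal A5. Its vinyl group must reach across the lactone ring, hence the boat-like transition state. The [3,3] shift forms C1–C2 and breaks C4–O, and hydrolysis of the silyl ester would give acid A6.
- In its favour: C1 is created directly with its ether oxygen and its carboxyl, cis to O5, by suprafacial transfer of chirality from the former lactone C6. On this point the alternative is better than the chosen plan, which needs a lactone detour and a radical decarboxylative hydroxylation. The rearrangement is intramolecular and stereospecific.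
- Against it: A4 has two stereocentres and must itself be made by asymmetric synthesis. The α-alkoxy lactone has to be enolised cleanly, and the boat transition state is strained. O3 and O4 are still missing and would have to come from a syn-dihydroxylation of C3=C4 anti to the silyloxy group. The differentially protected product then needs esterification and deprotection before galloylation.
- Comparison: Structurally the chosen plan takes C3–C5 ready-made from a pentose and makes only C1 stereogenic, by geometric necessity; the alternative sets C1 elegantly but needs a later facial selection for two centres. Mechanistically a pericyclic shift stands against a double SN2, both well understood. In step count the two are about equal at best once the preparation of A4 is counted.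

Alternative 3: The cut removes the C1–O and C4–O bonds together and traces the 1,4-dioxygen pattern to the cyclohexadiene ester A7.
- Forward step: A [4+2] photooxygenation across C1 and C4 of A7, anti to the C5 silyloxy group, would give endoperoxide A8 with O1 and O4 cis to each other and trans to O5, as the target requires.
- In its favour: Two C–O bonds, including the tertiary C1–O, are made in one reagent-free step with the correct relative configuration. In atom economy and in the directness with which the tertiary carbinol is reached, this alternative is better than the chosen plan.
- Against it: A7 is one 1,4-elimination of its silyloxy group away from an aromatic ring, and its diene is deactivated by the ester toward an electrophilic dienophile. A8 has a C4–H next to the O–O bond and is open to a base-induced Kornblum–DeLaMare rearrangement. After O–O reduction, the C2=C3 double bond must still be hydrated with oxygen on C3 only, on the face of O4, and hydrogen on C2. That is a combined regio- and facial-selectivity problem needing several steps.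
- Comparison: Structurally the chosen plan creates no stereocentre by facial selection, whereas here the C5 centre must first be made enantioselectively and then direct two further selections. Mechanistically a concerted cycloaddition stands against a radical chain for the C1–O bond. In step count it is shorter on paper to an oxygenated ring, but the O3 problem and the access to enantiopure A7 bring it level or worse.

Key step: step 6

Remark on the chemistry: the anomeric composition of 2 is immaterial because the anomeric carbon is reduced in step 2; 1, 7 and 19 are taken as purchased.

## Route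

Step 1
Reactants: 1 D-arabinose
Product: 2 3,4-O-isopropylidene-β-D-arabinopyranose
Conditions: Me2C(OMe)2, TsOH·H2O (cat.), DMF, rt
Reagents that add atoms: 2,2-dimethoxypropane, COC(C)(C)OC
Why: Acid-catalysed transketalisation (acetonide formation); the pyranose offers one cis-vicinal diol, O3/O4, so the kinetic dioxolane should form there and leave O1 and O2 free. No lasting stereocentre is made.

Step 2
Reactants: 2 3,4-O-isopropylidene-β-D-arabinopyranose
Product: 3 3,4-O-isopropylidene-D-arabinitol
Conditions: NaBH4, MeOH, 0 °C → rt
Reagents that add atoms: none
Why: Borohydride reduction of the open-chain aldehyde in equilibrium with the lactol; the acetonide is stable to the basic medium and C2–C4 are not touched.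

Step 3
Reactants: 3 3,4-O-isopropylidene-D-arabinitol
Product: 4 1,2,5-tris-O-(tert-butyldimethylsilyl)-3,4-O-isopropylidene-D-arabinitol
Conditions: TBSCl (3.6 equiv), imidazole, DMAP (cat.), DMF, rt → 40 °C
Reagents that add atoms: tert-butyldimethylsilyl chloride, CC(C)(C)[Si](C)(C)Cl
Why: Exhaustive silyl ether formation needs no selectivity and masks O2 before any leaving group exists at C1 or C5, which excludes oxirane and 2,5-anhydro ring formation later.

Step 4
Reactants: 4 1,2,5-tris-O-(tert-butyldimethylsilyl)-3,4-O-isopropylidene-D-arabinitol
Product: 5 2-O-(tert-butyldimethylsilyl)-3,4-O-isopropylidene-D-arabinitol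
Conditions: HF·pyridine, pyridine, THF, 0 °C → rt
Reagents that add atoms: none
Why: Selective fluoride desilylation; primary TBS ethers are cleaved much faster than the hindered secondary one, and the buffered, slightly acidic medium should suppress 1,2-silyl migration and spare the acetonide.

Step 5
Reactants: 5 2-O-(tert-butyldimethylsilyl)-3,4-O-isopropylidene-D-arabinitol
Product: 6 2-O-(tert-butyldimethylsilyl)-1,5-dideoxy-1,5-diiodo-3,4-O-isopropylidene-D-arabinitol
Conditions: I2, PPh3, imidazole, toluene–MeCN, 0 °C → rt
Reagents that add atoms: iodine, [I][I]
Why: Appel-type iodination; both primary hydroxyls are converted through alkoxyphosphonium ions and SN2 attack by iodide at CH2, and with O2 silylated no intramolecular ether formation can compete.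

Step 6
Reactants: 6 2-O-(tert-butyldimethylsilyl)-1,5-dideoxy-1,5-diiodo-3,4-O-isopropylidene-D-arabinitol; 7 dibenzyl malonate
Product: 9 dibenzyl (3R,4R,5R)-5-(tert-butyldimethylsilyloxy)-3,4-(isopropylidenedioxy)cyclohexane-1,1-dicarboxylate, via monoalkylated iodo malonate 8 (not isolated)
Conditions: NaH (2.2 equiv), THF–DMF, 0 → 60 °C
Reagents that add atoms: none
Why: NaH converts 7 into its sodium enolate, which displaces one primary iodide of 6 by SN2 to give 8 (drawn for first attack at sugar C5; attack at sugar C1 first gives the regioisomeric monoalkylated malonate and the same ring), and 8 is deprotonated by the second equivalent of base so that its enolate carbon displaces the remaining iodide intramolecularly. The closest known reaction type is the malonic ester double alkylation with α,ω-dihalides (Perkin alicyclic synthesis), which extends to sugar-derived 1,5-dihalides. The ring closes in the 6-exo-tet mode, the breaking C–I bond lying outside the forming cyclohexane. No stereocentre is created: the new quaternary carbon carries two identical benzyl ester arms, and the three carbinol centres are untouched because both displacements occur at CH2 carbons. Substitution should win over elimination because the nucleophile is a soft, weakly basic stabilised carbanion, the leaving groups are primary iodides, and the only β-hydrogens sit on oxygen-bearing carbons whose removal would have to give enol ethers. Cyclisation should win over a second intermolecular alkylation because the chain is bent by the cis-fused dioxolane and only one equivalent of 7 is present at moderate dilution, and C-alkylation is preferred because O-alkylation would need an eight-membered ring. The silyl ether and acetonide are inert to the enolate, and the absence of any free hydroxyl in 6 excludes ether formation.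

Step 7
Reactants: 9 dibenzyl (3R,4R,5R)-5-(tert-butyldimethylsilyloxy)-3,4-(isopropylidenedioxy)cyclohexane-1,1-dicarboxylate
Product: 11 benzyl (1R,3R,4R,5R)-3,4-(isopropylidenedioxy)-7-oxo-6-oxabicyclo[3.2.1]octane-1-carboxylate, via hydroxy diester 10 (not isolated)
Conditions: Bu4NF, THF, 0 °C → rt
Reagents that add atoms: none
Why: Fluoride desilylation frees the O5 alkoxide, which attacks the one ester on its own face (intramolecular transesterification, γ-lactone across the 1,3-diaxial positions) and expels benzyl alcohol. C1 becomes stereogenic here, its configuration fixed because the lactone bridge cannot reach the trans ester; no free malonic acid is ever formed.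

Step 8
Reactants: 11 benzyl (1R,3R,4R,5R)-3,4-(isopropylidenedioxy)-7-oxo-6-oxabicyclo[3.2.1]octane-1-carboxylate
Product: 12 (1R,3R,4R,5R)-3,4-(isopropylidenedioxy)-7-oxo-6-oxabicyclo[3.2.1]octane-1-carboxylic acid
Conditions: H2 (1 atm), 10% Pd/C, EtOAc, rt
Reagents that add atoms: none
Why: Hydrogenolysis of the benzyl ester under neutral conditions; the acid should not decarboxylate thermally because the required enol would sit at a bridgehead (Bredt's rule).

Step 9
Reactants: 12 (1R,3R,4R,5R)-3,4-(isopropylidenedioxy)-7-oxo-6-oxabicyclo[3.2.1]octane-1-carboxylic acid
Product: 15 3,4-O-isopropylidene-1,5-quinide, via Barton ester 13 (not isolated), via bridgehead hydroperoxide 14 (not isolated)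
Conditions: DCC, 1-hydroxypyridine-2(1H)-thione, DMAP (cat.), CH2Cl2, 0 °C → rt, dark; then t-BuSH, O2, hν (tungsten lamp), 0 °C; then PPh3, rt
Reagents that add atoms: dioxygen, O=O; 1-hydroxypyridine-2(1H)-thione, On1ccccc1=S (its atoms remain only in intermediate 13)
Why: Barton decarboxylative hydroxylation: the thiohydroxamate ester 13 fragments in a radical chain to CO2 and the C1 bridgehead radical, which is trapped by O2; the peroxyl radical takes hydrogen from the thiol to give 14, and PPh3 reduces O–O to the alcohol. The bridgehead radical can be trapped only from outside the cage, so the hydroxyl takes the place of the carboxyl with retention, on the acetonide face.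

Step 10
Reactants: 15 3,4-O-isopropylidene-1,5-quinide
Product: 17 benzyl 3,4-O-isopropylidenequinate, via cesium carboxylate 16 (not isolated)
Conditions: CsOH·H2O (1.05 equiv), THF–H2O, 0 °C → rt; evaporate; BnBr, DMF, rt
Reagents that add atoms: cesium hydroxide, [Cs+].[OH-]; benzyl bromide, BrCc1ccccc1
Why: Saponification of the strained γ-lactone by one equivalent of hydroxide, then SN2 O-alkylation of the cesium carboxylate; the neutral hydroxyls are not alkylated without added base. Omitting acidification means the hydroxy acid that would relactonise is never formed.

Step 11
Reactants: 17 benzyl 3,4-O-isopropylidenequinate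
Product: 18 benzyl quinate
Conditions: AcOH–H2O (4:1), 50 °C
Reagents that add atoms: none
Why: Acid-catalysed acetal hydrolysis of the cis-fused dioxolane; aqueous acetic acid is mild enough to leave the benzyl ester, and the water present disfavours lactonisation.

Step 12
Reactants: 18 benzyl quinate; 19 3,4,5-tris(benzyloxy)benzoyl chloride (three equivalents consumed)
Product: 20 benzyl 3,4,5-tris-O-[3,4,5-tris(benzyloxy)benzoyl]quinate
Conditions: 19 (3.6 equiv), pyridine, DMAP (cat.), CH2Cl2, 0 °C → rt
Reagents that add atoms: 3,4,5-tris(benzyloxy)benzoyl chloride (second equivalent of 19), O=C(Cl)c1cc(OCc2ccccc2)c(OCc2ccccc2)c(OCc2ccccc2)c1; 3,4,5-tris(benzyloxy)benzoyl chloride (third equivalent of 19), O=C(Cl)c1cc(OCc2ccccc2)c(OCc2ccccc2)c(OCc2ccccc2)c1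
Why: DMAP-catalysed acylation of alcohols by an acid chloride; one molecule of 18 takes up three molecules of 19, one each at O3, O4 and O5, with loss of three HCl as pyridinium chloride. The tertiary O1, hindered and deactivated by the adjacent ester, should be spared at this stoichiometry and temperature, and no stereocentre is touched.

Step 13
Reactants: 20 benzyl 3,4,5-tris-O-[3,4,5-tris(benzyloxy)benzoyl]quinate
Product: 21 3,4,5-tri-O-galloylquinic acid
Conditions: H2 (1 atm), 10% Pd/C, THF–EtOAc, rt
Reagents that add atoms: none
Why: Catalytic hydrogenolysis of the nine benzyl ethers and the benzyl ester; the neutral, non-nucleophilic medium should leave the three aryl esters and the pyrogallol units intact, and no stereocentre is affected.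

## Compound list

1 | D-arabinose | O=C[C@@H](O)[C@H](O)[C@H](O)CO | starting material
2 | 3,4-O-isopropylidene-β-D-arabinopyranose | O[C@H]1[C@@H](O)[C@@H]2OC(C)(C)O[C@@H]2CO1 | intermediate
3 | 3,4-O-isopropylidene-D-arabinitol | OC[C@H]1OC(C)(C)O[C@H]1[C@H](O)CO | intermediate
4 | 1,2,5-tris-O-(tert-butyldimethylsilyl)-3,4-O-isopropylidene-D-arabinitol | CC(C)(C)[Si](C)(C)OC[C@H]1OC(C)(C)O[C@H]1[C@H](O[Si](C)(C)C(C)(C)C)CO[Si](C)(C)C(C)(C)C | intermediate
5 | 2-O-(tert-butyldimethylsilyl)-3,4-O-isopropylidene-D-arabinitol | OC[C@H]1OC(C)(C)O[C@H]1[C@H](O[Si](C)(C)C(C)(C)C)CO | intermediate
6 | 2-O-(tert-butyldimethylsilyl)-1,5-dideoxy-1,5-diiodo-3,4-O-isopropylidene-D-arabinitol | IC[C@H]1OC(C)(C)O[C@H]1[C@H](O[Si](C)(C)C(C)(C)C)CI | intermediate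
7 | dibenzyl malonate | O=C(OCc1ccccc1)CC(=O)OCc1ccccc1 | starting material
8 | dibenzyl 2-[2-O-(tert-butyldimethylsilyl)-1,5-dideoxy-1-iodo-3,4-O-isopropylidene-D-arabinitol-5-yl]malonate (monoalkylated iodo malonate, drawn for first attack at sugar C5) | O=C(OCc1ccccc1)C(C[C@H]1OC(C)(C)O[C@H]1[C@H](O[Si](C)(C)C(C)(C)C)CI)C(=O)OCc1ccccc1 | intermediate
9 | dibenzyl (3R,4R,5R)-5-(tert-butyldimethylsilyloxy)-3,4-(isopropylidenedioxy)cyclohexane-1,1-dicarboxylate (O3/O4 cis, O5 trans to O4) | CC(C)(C)[Si](C)(C)O[C@@H]1CC(C(=O)OCc2ccccc2)(C(=O)OCc2ccccc2)C[C@H]2OC(C)(C)O[C@@H]12 | intermediate
10 | dibenzyl (3R,4S,5R)-5-hydroxy-3,4-(isopropylidenedioxy)cyclohexane-1,1-dicarboxylate (hydroxy diester, same spatial arrangement as 9) | O[C@@H]1CC(C(=O)OCc2ccccc2)(C(=O)OCc2ccccc2)C[C@H]2OC(C)(C)O[C@@H]12 | intermediate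
11 | benzyl (1R,3R,4R,5R)-3,4-(isopropylidenedioxy)-7-oxo-6-oxabicyclo[3.2.1]octane-1-carboxylate (quinide skeleton; lactone from O5 to the cis carboxyl, benzyl ester on bridgehead C1 on the acetonide face) | O=C1O[C@@H]2C[C@@]1(C(=O)OCc1ccccc1)C[C@H]3OC(C)(C)O[C@@H]23 | intermediate
12 | (1R,3R,4R,5R)-3,4-(isopropylidenedioxy)-7-oxo-6-oxabicyclo[3.2.1]octane-1-carboxylic acid (same spatial arrangement as 11) | O=C1O[C@@H]2C[C@@]1(C(=O)O)C[C@H]3OC(C)(C)O[C@@H]23 | intermediate
13 | 2-thioxopyridin-1(2H)-yl ester of 12 (Barton ester, same spatial arrangement as 12) | O=C1O[C@@H]2C[C@@]1(C(=O)On1ccccc1=S)C[C@H]3OC(C)(C)O[C@@H]23 | intermediate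
14 | (1S,3R,4R,5R)-1-hydroperoxy-3,4-(isopropylidenedioxy)-6-oxabicyclo[3.2.1]octan-7-one (bridgehead hydroperoxide, OOH on the acetonide face) | O=C1O[C@@H]2C[C@@]1(OO)C[C@H]3OC(C)(C)O[C@@H]23 | intermediate
15 | 3,4-O-isopropylidene-1,5-quinide ((1S,3R,4R,5R)-1-hydroxy-3,4-(isopropylidenedioxy)-6-oxabicyclo[3.2.1]octan-7-one) | O=C1O[C@@H]2C[C@@]1(O)C[C@H]3OC(C)(C)O[C@@H]23 | intermediate
16 | cesium 3,4-O-isopropylidenequinate | O[C@@H]1C[C@](O)(C(=O)[O-])C[C@H]2OC(C)(C)O[C@@H]12.[Cs+] | intermediate
17 | benzyl 3,4-O-isopropylidenequinate | O[C@@H]1C[C@](O)(C(=O)OCc2ccccc2)C[C@H]2OC(C)(C)O[C@@H]12 | intermediate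
18 | benzyl quinate (O1, O3, O4 on one face; O5 and the ester carbon on the other) | O[C@@H]1C[C@](O)(C(=O)OCc2ccccc2)C[C@@H](O)[C@H]1O | intermediate
19 | 3,4,5-tris(benzyloxy)benzoyl chloride | O=C(Cl)c1cc(OCc2ccccc2)c(OCc2ccccc2)c(OCc2ccccc2)c1 | starting material
20 | benzyl 3,4,5-tris-O-[3,4,5-tris(benzyloxy)benzoyl]quinate | O=C(O[C@@H]1C[C@](O)(C(=O)OCc2ccccc2)C[C@@H](OC(=O)c2cc(OCc3ccccc3)c(OCc3ccccc3)c(OCc3ccccc3)c2)[C@H]1OC(=O)c1cc(OCc2ccccc2)c(OCc2ccccc2)c(OCc2ccccc2)c1)c1cc(OCc2ccccc2)c(OCc2ccccc2)c(OCc2ccccc2)c1 | intermediate
21 | 3,4,5-tri-O-galloylquinic acid | O=C(O[C@@H]1C[C@](O)(C(=O)O)C[C@@H](OC(=O)c2cc(O)c(O)c(O)c2)[C@H]1OC(=O)c1cc(O)c(O)c(O)c1)c1cc(O)c(O)c(O)c1 | target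

## Step count and least certain steps

Total: 13 steps. Longest linear sequence: 13 steps (1 to 21); 7 and 19 are bought and enter at steps 6 and 12.

Step 6 (key step). The most likely failure is slow substitution at the β-oxygenated, β-branched primary iodides. That would let dehydroiodination to enol ethers, intermolecular double alkylation, or iodide-induced debenzylation of the malonate at the required temperature compete. The fallback changes the electrophile class so that the reaction can run cold. It sets out from 5, which with Tf2O and 2,6-lutidine in CH2Cl2 at −40 °C should give the 1,5-bis(trifluoromethanesulfonate) F1. Treating F1 with the sodium enolate of 7 (NaH, THF, −20 °C → rt, second equivalent of base for ring closure) should give the same cyclohexane, and the route is rejoined at 9.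

Step 9. The radical chain may be diverted by hydrogen transfer from the thiol to the bridgehead radical (reductive decarboxylation instead of oxygenation). The hindered acid may form its thiohydroxamate ester incompletely, and the α-hydroperoxy lactone may fragment before it is reduced. The fallback replaces the oxygen/thiol chain by radical–radical trapping. It sets out from 12, converted to 13 as in step 9. Irradiating 13 under argon with 2,2,6,6-tetramethylpiperidin-1-oxyl, without thiol or oxygen, should give the bridgehead alkoxyamine F2. Reductive N–O cleavage of F2 with Zn dust in AcOH–THF–H2O at rt should give the tertiary alcohol, and the route is rejoined at 15.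

Step 4. The selectivity between primary and secondary silyl ether cleavage may be incomplete (over- or under-desilylation), or the silyl group may migrate from O2 to O1. The fallback reverses the order of events and uses sulfonates. It sets out from 3, whose two primary hydroxyls should be tosylated selectively (TsCl, 2.1 equiv, pyridine, −20 °C, kept cold to avoid anhydro ring formation) to give the ditosylate F3. Silylation of O2 with TBSOTf and 2,6-lutidine at −78 °C should give the silylated ditosylate F4, and halide exchange (NaI, butanone, reflux) should give the diiodide; the route is rejoined at 6.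

Step 10. The hydroxy ester may relactonise, by attack of O5 on the benzyl ester with loss of benzyl alcohol, during alkylation, concentration or the following acid step. The fallback goes through the fully deprotected acid. It sets out from 15, which on heating with aqueous acid (sulfonic acid resin in its H+ form, H2O, 60 °C) should lose the acetonide and open to quinic acid F5. The cesium salt of F5 (Cs2CO3, DMF) with BnBr should give the benzyl ester, and the route is rejoined at 18.

Step 12. Acylation may stop before the central O4, which sits between two bulky esters. Acyl migration and lactonisation of O5 onto the benzyl ester are the competing processes. The fallback divides the acylation into two less crowded events and caps O5 before the acetonide is removed. It sets out from 17, which with 19 (1.3 equiv, pyridine, DMAP) should give the 5-O-acyl acetonide F6. Acetal hydrolysis (AcOH–H2O, 50 °C) should give the 3,4-diol F7, and a second acylation with 19 (2.6 equiv) should complete the triester; the route is rejoined at 20.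

## Further compounds

F1 | step 6 | 2-O-(tert-butyldimethylsilyl)-3,4-O-isopropylidene-1,5-bis-O-(trifluoromethylsulfonyl)-D-arabinitol | O=S(=O)(OC[C@H]1OC(C)(C)O[C@H]1[C@H](O[Si](C)(C)C(C)(C)C)COS(=O)(=O)C(F)(F)F)C(F)(F)F
F2 | step 9 | 3,4-(isopropylidenedioxy)-1-[(2,2,6,6-tetramethylpiperidin-1-yl)oxy]-6-oxabicyclo[3.2.1]octan-7-one (configuration as 15) | O=C1O[C@@H]2C[C@@]1(ON4C(C)(C)CCCC4(C)C)C[C@H]3OC(C)(C)O[C@@H]23
F3 | step 4 | 3,4-O-isopropylidene-1,5-di-O-(4-methylbenzenesulfonyl)-D-arabinitol | Cc1ccc(cc1)S(=O)(=O)OC[C@H]1OC(C)(C)O[C@H]1[C@H](O)COS(=O)(=O)c1ccc(C)cc1
F4 | step 4 | 2-O-(tert-butyldimethylsilyl)-3,4-O-isopropylidene-1,5-di-O-(4-methylbenzenesulfonyl)-D-arabinitol | Cc1ccc(cc1)S(=O)(=O)OC[C@H]1OC(C)(C)O[C@H]1[C@H](O[Si](C)(C)C(C)(C)C)COS(=O)(=O)c1ccc(C)cc1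
F5 | step 10 | quinic acid | O[C@@H]1C[C@](O)(C(=O)O)C[C@@H](O)[C@H]1O
F6 | step 12 | benzyl 3,4-O-isopropylidene-5-O-[3,4,5-tris(benzyloxy)benzoyl]quinate | O=C(O[C@@H]1C[C@](O)(C(=O)OCc2ccccc2)C[C@H]2OC(C)(C)O[C@@H]12)c1cc(OCc2ccccc2)c(OCc2ccccc2)c(OCc2ccccc2)c1
F7 | step 12 | benzyl 5-O-[3,4,5-tris(benzyloxy)benzoyl]quinate | O=C(O[C@@H]1C[C@](O)(C(=O)OCc2ccccc2)C[C@@H](O)[C@H]1O)c1cc(OCc2ccccc2)c(OCc2ccccc2)c(OCc2ccccc2)c1
A1 | alternative 1 | benzyl 3,4,5-tri-O-propioloylquinate | C#CC(=O)O[C@@H]1C[C@](O)(C(=O)OCc2ccccc2)C[C@@H](OC(=O)C#C)[C@H]1OC(=O)C#C
A2 | alternative 1 | 3,4-bis(benzyloxy)furan | C(Oc1cocc1OCc1ccccc1)c1ccccc1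
A3 | alternative 1 | benzyl 3,4,5-tris-O-[3,4-bis(benzyloxy)-5-hydroxybenzoyl]quinate | O=C(O[C@@H]1C[C@](O)(C(=O)OCc2ccccc2)C[C@@H](OC(=O)c2cc(O)c(OCc3ccccc3)c(OCc3ccccc3)c2)[C@H]1OC(=O)c1cc(O)c(OCc2ccccc2)c(OCc2ccccc2)c1)c1cc(O)c(OCc2ccccc2)c(OCc2ccccc2)c1
A4 | alternative 2 | 3-(benzyloxy)-5-(tert-butyldimethylsilyloxy)-6-vinyltetrahydro-2H-pyran-2-one, silyloxy and vinyl trans, C3 either way | C=C[C@@H]1OC(=O)C(OCc2ccccc2)C[C@H]1O[Si](C)(C)C(C)(C)C
A5 | alternative 2 | trimethylsilyl ketene acetal of A4 | C=C[C@@H]1OC(O[Si](C)(C)C)=C(OCc2ccccc2)C[C@H]1O[Si](C)(C)C(C)(C)C
A6 | alternative 2 | 1-(benzyloxy)-5-(tert-butyldimethylsilyloxy)cyclohex-3-ene-1-carboxylic acid, silyloxy cis to the carboxyl | CC(C)(C)[Si](C)(C)O[C@@H]1C[C@](OCc2ccccc2)(C(=O)O)CC=C1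
A7 | alternative 3 | benzyl 5-(tert-butyldimethylsilyloxy)cyclohexa-1,3-diene-1-carboxylate | O=C(OCc1ccccc1)C1=CC=C[C@H](O[Si](C)(C)C(C)(C)C)C1
A8 | alternative 3 | benzyl 8-(tert-butyldimethylsilyloxy)-2,3-dioxabicyclo[2.2.2]oct-5-ene-1-carboxylate, silyloxy anti to the peroxide bridge | CC(C)(C)[Si](C)(C)O[C@@H]1C[C@]2(C(=O)OCc3ccccc3)C=C[C@H]1OO2
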